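(The readings are simulated for substances that don't exist; the scatter is artificial.)

| setting | autumn | spring | Wednesday's | Saturday's |
|---|---|---|---|---|
| left-handed substrate | 0.40 M | 1.6 M | 0.79 M | 0.79 M |
| right-handed substrate | 0.40 M | 1.6 M | 0.79 M | 0.79 M |
| gas | 49 mM (held) | 49 mM (held) | 49 mM (held) | 49 mM (held) |
| remark | run made earlier | run made earlier |  |  |
| time |  |  | 20 h | 10 h |

- autumn (time / h: left-handed product / %, right-handed product / %): 1.50: 0.4, 0; 3.00: 0.8, 0; 5.00: 1.1, 0; 6.00: 1.8, 0.1; 8.00: 2.4, 0.4; 10.0: 3.0, 0.6; 12.0: 4.2, 1.1
- spring (time / h: left-handed product / %, right-handed product / %): 1.00: 0.3, 0.4; 1.33: 0.2, 0.4; 2.00: 0.3, 0; 3.00: 0.4, 0.2; 5.00: 0.9, 0.1; 8.00: 1.3, 0.7; 12.0: 2.3, 0.1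

(scatter of a reading: 0.3 percentage points)

* the flask that ends with the higher excess of left-handed product over right-handed product in the product, or "neither" when 2 percentage points or less lies between them (Wednesday's / Saturday's / neither)
* excess of left-handed product over right-handed product in the product at the end, Wednesday's
* excess of left-handed product over right-handed product in the product at the end, Saturday's

- partner is single-handed; left-handed substrate and right-handed substrate are mirror images of each other, charged as a racemate, each of them at the stated concentration
- at the start none of the gas is in solution
- an excess is the difference of the two amounts in percent of their sum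
- an excess is below zero if the other one leads
- the handed part of partner does not stay in what it makes, so the products of the two hands are mirror images too

**Time first.** Wednesday's flask stops at 20 h and Saturday's at 10 h, half the time, from the same charge, so I reckon the excess by the clock. The products are mirror images, so under thermodynamic control the excess ends at zero, and what I need is how fast the kinetic excess sinks.

**The ledger.** I pool the autumn run's last 3 readings against the scatter, centred on 10.0 h: the left-handed product's readings sum to 9.60 % and the right-handed product's to 2.10 %, so the books close at a pooled excess of 64.1 %. The spring run, with 1.6 M of each hand against 0.40 M, closes from 5.00 h to 12.0 h at 66.7 %, so in these readings the charge moves the excess little.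

**Halving time.** The right-handed product reads 0 % at 5.00 h, which a scatter of 0.3 percentage points cannot tell from a small amount, so I start the excess as whole purely as a working assumption and take it at any hour as the halving time over the halving time plus that hour. The ledger gives 17.9 h as this halving time of the excess, the hours after which it stands at half its start. My reckoning is 64.1 % for Saturday's and 47.2 % for Wednesday's, so Saturday's ends higher, by more than the margin of 2 points.

**The forecast.** It says Saturday's, with 60 % for Wednesday's and 95 % for Saturday's, on these grounds: “Saturday's therefore stops near the end of the lag, with almost pure left-handed product.” We part on Saturday's, where I stand 31 points lower.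

**The flasks.** Saturday's ends higher, Wednesday's at 60.0 % and Saturday's at 70.0 %.

    partner + left-handed substrate → left-handed product (k = 0.00580 M⁻¹ min⁻¹)
    partner + right-handed substrate → right-handed product (k = 6.20 × 10⁻⁴ M⁻¹ min⁻¹)
    left-handed substrate ⇌ right-handed substrate (k = 0.00460 min⁻¹)
    partner → decomposed reagent (k = 5.90 × 10⁻⁴ min⁻¹)
    gas ⇌ partner, rate k5*(csat - [partner]) (kL = 0.00350 min⁻¹)
    left-handed product ⇌ right-handed product (k = 2.80 × 10⁻⁴ min⁻¹)

**One flask further.** Saturday's result lies 5.9 points above my reckoning and Wednesday's 13 points above it, so my halving time runs short on both flasks, and the forecast's Wednesday figure stands while its Saturday figure falls to 70.0 %. Saturday's flask read on to 40 h is the next test: the same halving time gives 30.9 %, again low, and that flask holds 9.61 % of left-handed product and 3.65 % of right-handed product, an excess of 45.0 %.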